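Monday's run is where I start, since flask theta, set out below with the others, looks like Monday's flask in another dress.

| flask | starting material | partner | second substrate | catalyst | remark | time |
|---|---|---|---|---|---|---|
| Monday's | 0.050 M | 0.019 M (fed, over 50 s) | 0.10 M | 0.50 mM | run made earlier |  |
| Thursday's | 0.050 M | 0.083 M (fed, over 50 s) | 0.10 M | 0.50 mM | run made earlier |  |
| Wednesday's | 0.050 M | 0.045 M (fed, over 50 s) | 0.10 M | 0.28 mM | run made earlier |  |
| alpha | 0.050 M | 0.100 M (fed, over 15 s) | 0.100 M | 0.50 mM |  | 2.0 min |
| gamma | 0.050 M | 0.0300 M (fed, over 25 s) | 0.100 M | 0.50 mM |  | 2.0 min |
| theta | 0.20 M | 0.0450 M (fed, over 50 s) | 0.100 M | 0.12 mM |  | 2.0 min |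
| eta | 0.050 M | 0.0450 M (fed, over 50 s) | 0.100 M | 0.50 mM |  | 2.0 min |
| beta | 0.050 M | 0.0450 M (fed, over 80 s) | 0.100 M | 0.30 mM |  | 2.0 min |

- Monday's (time / s: target / %): 10.0: 2.6; 20.0: 7.6; 50.0: 23.2; 120: 23.6
- Thursday's (time / s: target / %): 30.0: 46.5; 60.0: 78.3; 90.0: 80.1; 120: 76.5
- Wednesday's (time / s: target / %): 30.0: 22.0; 60.0: 44.8; 90.0: 48.7; 120: 47.8

(readings scatter by 0.5 percentage points)

- candidate steps: target + catalyst <-> isomer of the product + catalyst; partner -> decomposed reagent; starting material + partner + catalyst -> catalyst + target; second substrate + partner + catalyst -> catalyst + second product

- the flasks by amount of target, in percent of the starting material charged, highest first, at 2.0 min (alpha / gamma / theta / eta / beta)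
- the same order at 12 s (alpha / gamma / theta / eta / beta)
- the amount of target, in percent of the starting material charged of the flask you put first, at 2.0 min
- the amount of target, in percent of the starting material charged of the flask you put last, at 2.0 min

Flask theta is charged with partner for 22.5% of its starting material, below the next lowest, gamma, at 60.0%. So partner is its limiting reagent, and I expect theta last. Monday's last reading gives 62.1% as the part of the charged partner that stands as target at the end, the capture share.

Can a share be carried from one flask to another? On Monday, target follows the dose after a lag of about 4.80 s, far shorter than the 50 s of dosing, so partner is used about as it arrives. Each partner then chooses between the step with starting material, whose rate goes with catalyst times starting material, and its other exits, which I take as they were on Monday. That product in theta is 96.0% of Monday's, so a first estimate is 14.0%.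

But Monday's share is net of a loss. After its dose, Thursday's target reads 80.1% and then 76.5%, which I read as a net fall of about 0.00153 s⁻¹ at Monday's catalyst level, from two readings that each carry a scatter of 0.5 percentage points. Target made around the middle of the dose is 95.0 s old at the end, so I put Monday's gross capture at about 71.8%. Theta has 24.0% of that catalyst and the same dose time, so it should lose 3.43% of its target, if that step goes with catalyst. This gives 15.6%.

A second doubt is that starting material is consumed. By my gross capture, Monday's flask keeps on average over the run about 86.4% of its charge and theta about 91.9%, which moves my ratio of products to 102%. That is still close to parity, so I stay at my estimate.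

The forecast gives alpha > eta > beta > gamma > theta at 2.0 min and alpha > gamma > eta > beta > theta at 12 s, with 80% for alpha and 17.3% for theta, higher than my figure, and it reads that “about 70% of the dosed partner goes to target”.

Flask theta gives 16.5% and alpha 78.5%, and the order is alpha > eta > beta > gamma > theta at 2.0 min and alpha > gamma > eta > beta > theta at 12 s.

    target + catalyst ⇌ isomer of the product + catalyst, rate k1*[catalyst]*[target] forward; the back reaction follows from the equilibrium constant (K = 0.908, k = 4.68 M⁻¹ s⁻¹)
    partner → decomposed reagent (k = 0.0276 s⁻¹)
    starting material + partner + catalyst → catalyst + target (k = 4350 M⁻² s⁻¹)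
    second substrate + partner + catalyst → catalyst + second product (k = 70.3 M⁻² s⁻¹)

In flask theta, 0.00524% of the charged partner remains beside 82.7% of the charged starting material, and its target holds 73.4% of the charged partner. Flask gamma has Monday's catalyst and starting material but a dose of 25 s against 50 s; Monday's net capture share of 62.1% on its charge gives 37.3%, and gamma stands at 35.6%.

The earlier runs and the new flask are simulated for an exercise; scatter was added.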